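**Retrosynthetic overview**

1. Last ring (γ-lactone): the C18 tert-butyl ester opens a 7,8-epoxy-9-ketone at allylic C7 (C7–O bond, 8-OH); the same acid step frees C20–OH.
2. Ten-membered ring: intramolecular Horner–Wadsworth–Emmons at C7=C8 between a β-ketophosphonate on C9 and a (Z)-enal; C2 by 1,3-anti reduction directed by C14–OH.
3. Cyclohexene with quaternary C1 and C10: boat Ireland–Claisen rearrangement of a 6-alkenyl δ-lactone silyl ketene acetal (C1–C10 bond); C3 from MeLi, C4–C6 by enolate alkylation.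
4. δ-Lactone: (R)-3-(TBSO)glutaric acid monomethyl ester (C14) plus a (Z)-alkenyllithium from but-2-yne-1,4-diol, then syn-reduction (C12).
5. Ring order: δ-lactone → cyclohexene → ten-membered carbocycle → γ-lactone.

Assumptions: briarane numbering of the target is used for all intermediates (C1–C10 ten-membered ring; C1, C10–C14 cyclohexene; C15 = CH3 on C1; C16 = CH3 on C5; C17/C18/C19 = lactone CH/C=O/CH3; C20 = CH2O on C11; β = face of C15). Compounds 6 and 29 are bought as single enantiomers. PMB = 4-methoxybenzyl, TBS = tert-butyldimethylsilyl, TBDPS = tert-butyldiphenylsilyl. The route is a design; no step has been run.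

**Route**

Step 1
Reactants: 1 but-2-yne-1,4-diol
Product: 2 4-[(4-methoxybenzyl)oxy]but-2-yn-1-ol
Conditions: NaH (1 equiv), PMBCl (1 equiv), 1 (3 equiv), Bu4NI (cat.), THF/DMF, 0 °C → rt
Reagents that add atoms: 4-methoxybenzyl chloride COc1ccc(CCl)cc1
Why: Williamson etherification of the monosodium alkoxide, run with excess diol so that mono-alkylation dominates.

Step 2
Reactants: 2 4-[(4-methoxybenzyl)oxy]but-2-yn-1-ol
Product: 4 (2Z)-3-iodo-4-[(4-methoxybenzyl)oxy]but-2-en-1-ol, via sodium alkenylalanate 3 (not isolated)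
Conditions: Red-Al (1.6 equiv), THF, 0 °C; then I2, THF, −78 → 0 °C
Reagents that add atoms: iodine II
Why: Hydroxyl-directed trans-hydroalumination puts Al on the carbon remote from the free OH with H anti to it, and iodinolysis with retention fixes the (Z)-vinyl iodide in which iodine (later C12) is cis to C9.

Step 3
Reactants: 4 (2Z)-3-iodo-4-[(4-methoxybenzyl)oxy]but-2-en-1-ol
Product: 5 (2Z)-1-[(tert-butyldiphenylsilyl)oxy]-3-iodo-4-[(4-methoxybenzyl)oxy]but-2-ene
Conditions: TBDPSCl, imidazole, DMF, rt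
Reagents that add atoms: tert-butyl(chloro)diphenylsilane CC(C)(C)[Si](Cl)(c1ccccc1)c1ccccc1
Why: Imidazole-promoted silylation of the primary alcohol gives a robust ether that survives the later HF/MeCN step and keeps the Z-γ-oxy-enone from cyclising.

Step 4
Reactants: 6 (3R)-3-[(tert-butyldimethylsilyl)oxy]-5-methoxy-5-oxopentanoic acid
Product: 7 (3S)-3-[(tert-butyldimethylsilyl)oxy]-5-[methoxy(methyl)amino]-5-oxopentanoic acid
Conditions: MeNHOMe·HCl (1.5 equiv), iPrMgCl (4.5 equiv), THF, −20 → 0 °C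
Reagents that add atoms: N,O-dimethylhydroxylamine hydrochloride CNOC.Cl
Why: Weinreb amide formation by magnesium-amide aminolysis of the methyl ester while the acid is masked as its magnesium carboxylate; making the ester arm of 6 the future C12 acyl group gives C14 the sense needed for the target (the stereocentre is not touched, only its CIP label changes).

Step 5
Reactants: 5 (2Z)-1-[(tert-butyldiphenylsilyl)oxy]-3-iodo-4-[(4-methoxybenzyl)oxy]but-2-ene; 7 (3S)-3-[(tert-butyldimethylsilyl)oxy]-5-[methoxy(methyl)amino]-5-oxopentanoic acid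
Product: 9 (3S,6Z)-3-(TBSO)-8-(TBDPSO)-6-(PMBOCH2)-5-oxooct-6-enoic acid, via alkenyllithium 8 (not isolated)
Conditions: 5, t-BuLi (2.1 equiv), Et2O, −78 °C; add to 7 + LiHMDS (1.05 equiv), THF, −78 → −30 °C; aq. NH4Cl
Reagents that add atoms: none
Why: Iodine–lithium exchange with retention of olefin geometry followed by Weinreb ketone synthesis (lithium carboxylate inert, chelated tetrahedral intermediate prevents over-addition) forms the C11–C12 bond.

Step 6
Reactants: 9 (3S,6Z)-3-(TBSO)-8-(TBDPSO)-6-(PMBOCH2)-5-oxooct-6-enoic acid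
Product: 10 (3S,6Z)-8-(TBDPSO)-3-hydroxy-6-(PMBOCH2)-5-oxooct-6-enoic acid
Conditions: 48% aq. HF, MeCN, 0 °C
Reagents that add atoms: none
Why: Acidic fluoride desilylation removes the secondary TBS ether far faster than the primary TBDPS ether and leaves the PMB ether intact.

Step 7
Reactants: 10 (3S,6Z)-8-(TBDPSO)-3-hydroxy-6-(PMBOCH2)-5-oxooct-6-enoic acid
Product: 12 (4S,6R)-6-[(2Z)-4-(TBDPSO)-1-(PMBO)but-2-en-2-yl]-4-hydroxyoxan-2-one, via syn-dihydroxy acid 11 (not isolated)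
Conditions: Et2BOMe, NaBH4, THF/MeOH (4:1), −78 °C; AcOH, MeOH azeotrope; then PPTS (cat.), toluene, 60 °C
Reagents that add atoms: none
Why: Narasaka–Prasad reduction (axial hydride attack on the boron chelate of the β-hydroxy ketone) gives the 1,3-syn diol, so C12 (R) is controlled by C14, and acid-catalysed lactonisation then gives the 4,6-trans δ-lactone.

Step 8
Reactants: 12 (4S,6R)-6-[(2Z)-4-(TBDPSO)-1-(PMBO)but-2-en-2-yl]-4-hydroxyoxan-2-one
Product: 14 (3R,4S,6R)-6-[(2Z)-4-(TBDPSO)-1-(PMBO)but-2-en-2-yl]-4-hydroxy-3-methyloxan-2-one, via dilithio lactone enolate 13 (not isolated)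
Conditions: LDA (2.3 equiv), THF, −78 °C; MeI, DMPU, −78 → −40 °C
Reagents that add atoms: iodomethane CI
Why: Fráter–Seebach-type alkylation of the alkoxide enolate dianion (no β-elimination) introduces C15 anti to the C14 alkoxide; this centre becomes planar in step 9, so its configuration is immaterial.

Step 9
Reactants: 14 (3R,4S,6R)-6-[(2Z)-4-(TBDPSO)-1-(PMBO)but-2-en-2-yl]-4-hydroxy-3-methyloxan-2-one
Product: 16 (1R,2S,6S)-2-(TBDPSOCH2)-6-hydroxy-3-(PMBOCH2)-1-methylcyclohex-3-ene-1-carboxylic acid, via bis(trimethylsilyl) ketene acetal 15 (not isolated)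
Conditions: LDA (2.5 equiv), TMSCl/Et3N, THF, −78 °C → rt; toluene, 100 °C; 1 M HCl
Reagents that add atoms: none
Why: Ireland–Claisen rearrangement of the lactone silyl ketene acetal through the enforced boat transition state forms the C1–C10 bond on the enolate face carrying the C12 alkenyl group, so C1 (CO2H cis to the C14 oxygen) and C10 (C9 trans to CO2H, from the Z-olefin) are both set by the bought C14 centre via C12.

Step 10
Reactants: 16 (1R,2S,6S)-2-(TBDPSOCH2)-6-hydroxy-3-(PMBOCH2)-1-methylcyclohex-3-ene-1-carboxylic acid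
Product: 17 1-[(1R,2S,6S)-2-(TBDPSOCH2)-6-hydroxy-3-(PMBOCH2)-1-methylcyclohex-3-en-1-yl]ethan-1-one
Conditions: MeLi (5 equiv), Et2O/THF, 0 °C → rt; aq. NH4Cl
Reagents that add atoms: methyllithium [Li]C
Why: Addition of MeLi to the lithium carboxylate gives a stable gem-dialkoxide that collapses to the methyl ketone only on work-up (acid-to-ketone synthesis), supplying C3.

Step 11
Reactants: 18 prop-2-yn-1-ol
Product: 20 (2Z)-3-iodo-2-methylprop-2-en-1-ol, via alkenylmagnesium alkoxide 19 (not isolated)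
Conditions: MeMgBr (2.5 equiv), CuI (10 mol%), THF, −10 °C → rt; then I2, −20 °C
Reagents that add atoms: methylmagnesium bromide C[Mg]Br; iodine II
Why: Copper-catalysed anti-carbomagnesiation of propargyl alcohol through the chelated oxamagnesacycle, then iodinolysis with retention, gives the (Z)-trisubstituted olefin that becomes C5=C6.

Step 12
Reactants: 20 (2Z)-3-iodo-2-methylprop-2-en-1-ol
Product: 21 (1Z)-3-bromo-1-iodo-2-methylprop-1-ene
Conditions: CBr4, PPh3, CH2Cl2, 0 °C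
Reagents that add atoms: carbon tetrabromide BrC(Br)(Br)Br
Why: Appel bromination of the primary allylic alcohol leaves the vinyl iodide and the olefin geometry untouched.

Step 13
Reactants: 17 1-[(1R,2S,6S)-2-(TBDPSOCH2)-6-hydroxy-3-(PMBOCH2)-1-methylcyclohex-3-en-1-yl]ethan-1-one; 21 (1Z)-3-bromo-1-iodo-2-methylprop-1-ene
Product: 23 (4Z)-1-[(1R,2S,6S)-2-(TBDPSOCH2)-6-hydroxy-3-(PMBOCH2)-1-methylcyclohex-3-en-1-yl]-5-iodo-4-methylpent-4-en-1-one, via dilithio ketone enolate 22 (not isolated)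
Conditions: LDA (2.2 equiv), THF, −78 °C; 21, DMPU, −78 → −45 °C; AcOH, −78 °C
Reagents that add atoms: none
Why: Kinetic enolate alkylation: the ketone can enolise only toward C3 (C1 is quaternary), the alkoxide enolate dianion cannot undergo retro-aldol at low temperature, and the allylic bromide forms the C3–C4 bond.

Step 14
Reactants: 23 (4Z)-1-[(1R,2S,6S)-2-(TBDPSOCH2)-6-hydroxy-3-(PMBOCH2)-1-methylcyclohex-3-en-1-yl]-5-iodo-4-methylpent-4-en-1-one
Product: 24 (1S,4Z)-1-[(1S,2S,6S)-2-(TBDPSOCH2)-6-hydroxy-3-(PMBOCH2)-1-methylcyclohex-3-en-1-yl]-5-iodo-4-methylpent-4-en-1-ol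
Conditions: Me4NBH(OAc)3, MeCN/AcOH (1:1), −30 °C
Reagents that add atoms: none
Why: Evans–Saksena reduction: the C14 hydroxyl binds the triacetoxyborohydride and delivers hydride intramolecularly through a chair transition state (C13 and the C3 chain equatorial), giving the 1,3-anti diol, i.e. (2S).

Step 15
Reactants: 24 (1S,4Z)-1-[(1S,2S,6S)-2-(TBDPSOCH2)-6-hydroxy-3-(PMBOCH2)-1-methylcyclohex-3-en-1-yl]-5-iodo-4-methylpent-4-en-1-ol
Product: 25 2,14-diacetate of 24
Conditions: Ac2O, DMAP, pyridine, 40 °C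
Reagents that add atoms: acetic anhydride CC(=O)OC(C)=O
Why: DMAP-catalysed acetylation of both hindered secondary alcohols installs the two acetates of the target.

Step 16
Reactants: 25 2,14-diacetate of 24
Product: 26 C9 primary alcohol (25 without the TBDPS group)
Conditions: HF·pyridine, THF/pyridine, 0 °C → rt
Reagents that add atoms: none
Why: Fluoride desilylation frees the C9 alcohol; acetates, PMB ether and vinyl iodide are unaffected.

Step 17
Reactants: 26 C9 primary alcohol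
Product: 27 C9 aldehyde
Conditions: Dess–Martin periodinane, NaHCO3, CH2Cl2, 0 °C → rt
Reagents that add atoms: none
Why: Dess–Martin oxidation under buffered, non-basic conditions gives the β,γ-unsaturated aldehyde without epimerising C10 or moving the C11=C12 double bond.

Step 18
Reactants: 27 C9 aldehyde
Product: 28 C9 β-ketophosphonate
Conditions: N2CHP(O)(OMe)2, SnCl2 (20 mol%), CH2Cl2, rt
Reagents that add atoms: dimethyl (diazomethyl)phosphonate COP(=O)(OC)C=[N+]=[N-]
Why: Roskamp homologation (Lewis-acid-catalysed addition of the diazo compound to the aldehyde, 1,2-hydride shift, loss of N2) gives the β-ketophosphonate directly and introduces C8.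

Step 19
Reactants: 29 (2R)-2-bromopropanoic acid
Product: 30 tert-butyl (2R)-2-bromopropanoate
Conditions: t-BuOC(=NH)CCl3, BF3·OEt2 (cat.), cyclohexane/CH2Cl2, rt
Reagents that add atoms: tert-butyl 2,2,2-trichloroacetimidate CC(C)(C)OC(=N)C(Cl)(Cl)Cl
Why: Acid-catalysed tert-butylation of the carboxylic acid with the trichloroacetimidate does not touch the stereocentre.

Step 20
Reactants: 28 C9 β-ketophosphonate; 30 tert-butyl (2R)-2-bromopropanoate
Product: 32 C8-alkylated β-ketophosphonate, via sodium phosphonate enolate 31 (not isolated)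
Conditions: NaH, THF, 0 °C; then 30, DMF, 0 °C → rt
Reagents that add atoms: none
Why: SN2 alkylation of the soft phosphonate-stabilised enolate by the secondary α-bromo ester goes with inversion, so C17 (bought in 29) has the configuration of the target, while the C8 mixture is erased in step 22.

Step 21
Reactants: 32 C8-alkylated β-ketophosphonate
Product: 33 (Z)-enal phosphonate
Conditions: Pd(PPh3)4 (5 mol%), CO (1 atm), Bu3SnH (slow addition), THF, 50 °C
Reagents that add atoms: carbon monoxide [C-]#[O+]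
Why: Palladium-catalysed reductive carbonylation (formylation) of the vinyl iodide with CO/Bu3SnH proceeds with retention and gives the (Z)-enal, introducing C7.

Step 22
Reactants: 33 (Z)-enal phosphonate
Product: 34 tert-butyl (1S,2S,5Z,7E,10S,14S,17R)-2,14-diacetoxy-20-(PMBO)-9-oxobriara-5,7,11-trien-18-oate
Conditions: K2CO3, 18-crown-6, toluene (1 mM, syringe pump), 70 °C
Reagents that add atoms: none
Why: Intramolecular Horner–Wadsworth–Emmons olefination under high dilution closes the ten-membered ring at C7=C8 and should give the (7E)-enone (C6 anti to the C9 acyl group), as is usual for α-substituted β-ketophosphonates.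

Step 23
Reactants: 34 tert-butyl (1S,2S,5Z,7E,10S,14S,17R)-2,14-diacetoxy-20-(PMBO)-9-oxobriara-5,7,11-trien-18-oate
Product: 35 tert-butyl (1S,2S,5Z,7R,8S,10S,14S,17R)-2,14-diacetoxy-7,8-epoxy-20-(PMBO)-9-oxobriara-5,11-dien-18-oate
Conditions: t-BuOOH (decane), DBU, CH2Cl2, 0 °C → rt
Reagents that add atoms: tert-butyl hydroperoxide CC(C)(C)OO
Why: Weitz–Scheffer nucleophilic epoxidation: the peroxide anion adds 1,4 at C7 (1,6-addition at the disubstituted C5 is hindered) and closes with retention to the trans-epoxide; attack on the outer face of the E-olefin is expected to place the oxygen that becomes the 8α-OH (substrate control, not proven).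

Step 24
Reactants: 35 tert-butyl (1S,2S,5Z,7R,8S,10S,14S,17R)-2,14-diacetoxy-7,8-epoxy-20-(PMBO)-9-oxobriara-5,11-dien-18-oate
Product: 36 (1S,2S,5Z,7S,8S,10S,14S,17R)-2,14-diacetoxy-8,20-dihydroxy-9-oxobriara-5,11-dien-18,7-olide
Conditions: TFA/CH2Cl2 (1:4), anisole, 0 °C → rt; aq. NaHCO3
Reagents that add atoms: none
Why: Acid activates the epoxide and the tert-butyl ester carbonyl opens it at allylic C7 in a 5-exo SN2 process with inversion (loss of isobutene), giving the trans-fused γ-lactone with free 8-OH, while TFA also cleaves the PMB ether to release C20–OH.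

**Compound list**

1 | but-2-yne-1,4-diol | OCC#CCO | starting material
2 | 4-[(4-methoxybenzyl)oxy]but-2-yn-1-ol | COc1ccc(COCC#CCO)cc1 | intermediate
3 | sodium alkenylalanate (cyclic oxaluminole ate complex; Al on C11, O on C9, two 2-methoxyethoxy ligands) | COCCO[Al-]1(OCCOC)OCC=C1COCc1ccc(OC)cc1.[Na+] | intermediate (not isolated)
4 | (2Z)-3-iodo-4-[(4-methoxybenzyl)oxy]but-2-en-1-ol | OC/C=C(\I)COCc1ccc(OC)cc1 | intermediate
5 | (2Z)-1-[(tert-butyldiphenylsilyl)oxy]-3-iodo-4-[(4-methoxybenzyl)oxy]but-2-ene | CC(C)(C)[Si](OC/C=C(\I)COCc1ccc(OC)cc1)(c1ccccc1)c1ccccc1 | intermediate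
6 | (3R)-3-[(tert-butyldimethylsilyl)oxy]-5-methoxy-5-oxopentanoic acid | COC(=O)C[C@H](O[Si](C)(C)C(C)(C)C)CC(=O)O | starting material
7 | (3S)-3-[(tert-butyldimethylsilyl)oxy]-5-[methoxy(methyl)amino]-5-oxopentanoic acid | CON(C)C(=O)C[C@H](O[Si](C)(C)C(C)(C)C)CC(=O)O | intermediate
8 | (Z)-alkenyllithium from 5 (Li in place of I) | [Li]/C(COCc1ccc(OC)cc1)=C\CO[Si](c1ccccc1)(c1ccccc1)C(C)(C)C | intermediate (not isolated)
9 | (3S,6Z)-3-[(tert-butyldimethylsilyl)oxy]-8-[(tert-butyldiphenylsilyl)oxy]-6-{[(4-methoxybenzyl)oxy]methyl}-5-oxooct-6-enoic acid | OC(=O)C[C@@H](O[Si](C)(C)C(C)(C)C)CC(=O)/C(COCc1ccc(OC)cc1)=C\CO[Si](c1ccccc1)(c1ccccc1)C(C)(C)C | intermediate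
10 | (3S,6Z)-8-[(tert-butyldiphenylsilyl)oxy]-3-hydroxy-6-{[(4-methoxybenzyl)oxy]methyl}-5-oxooct-6-enoic acid | OC(=O)C[C@@H](O)CC(=O)/C(COCc1ccc(OC)cc1)=C\CO[Si](c1ccccc1)(c1ccccc1)C(C)(C)C | intermediate
11 | (3S,5R,6Z)-8-[(tert-butyldiphenylsilyl)oxy]-3,5-dihydroxy-6-{[(4-methoxybenzyl)oxy]methyl}oct-6-enoic acid (syn diol) | OC(=O)C[C@@H](O)C[C@@H](O)/C(COCc1ccc(OC)cc1)=C\CO[Si](c1ccccc1)(c1ccccc1)C(C)(C)C | intermediate (not isolated)
12 | (4S,6R)-6-[(2Z)-4-[(tert-butyldiphenylsilyl)oxy]-1-[(4-methoxybenzyl)oxy]but-2-en-2-yl]-4-hydroxyoxan-2-one (4,6-trans) | O=C1O[C@@H](/C(COCc2ccc(OC)cc2)=C\CO[Si](c2ccccc2)(c2ccccc2)C(C)(C)C)C[C@H](O)C1 | intermediate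
13 | dilithium alkoxide enolate of 12 | [Li]OC1=C[C@@H](O[Li])C[C@H](/C(COCc2ccc(OC)cc2)=C\CO[Si](c2ccccc2)(c2ccccc2)C(C)(C)C)O1 | intermediate (not isolated)
14 | (3R,4S,6R)-6-[(2Z)-4-[(tert-butyldiphenylsilyl)oxy]-1-[(4-methoxybenzyl)oxy]but-2-en-2-yl]-4-hydroxy-3-methyloxan-2-one (3,4-trans; the 3-epimer is equally usable) | O=C1O[C@@H](/C(COCc2ccc(OC)cc2)=C\CO[Si](c2ccccc2)(c2ccccc2)C(C)(C)C)C[C@H](O)[C@H]1C | intermediate
15 | bis(trimethylsilyl) ketene acetal of 14 (5-methyl-4,6-bis(trimethylsilyloxy)-3,4-dihydro-2H-pyran carrying the alkenyl group on C2) | C[Si](C)(C)OC1=C(C)[C@@H](O[Si](C)(C)C)C[C@H](/C(COCc2ccc(OC)cc2)=C\CO[Si](c2ccccc2)(c2ccccc2)C(C)(C)C)O1 | intermediate (not isolated)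
16 | (1R,2S,6S)-2-{[(tert-butyldiphenylsilyl)oxy]methyl}-6-hydroxy-3-{[(4-methoxybenzyl)oxy]methyl}-1-methylcyclohex-3-ene-1-carboxylic acid (ring C1/C2/C3/C4/C5/C6 = briarane C1/C10/C11/C12/C13/C14; CO2H = C2) | O[C@H]1CC=C(COCc2ccc(OC)cc2)[C@H](CO[Si](c2ccccc2)(c2ccccc2)C(C)(C)C)[C@@]1(C)C(=O)O | intermediate
17 | 1-[(1R,2S,6S)-2-{[(tert-butyldiphenylsilyl)oxy]methyl}-6-hydroxy-3-{[(4-methoxybenzyl)oxy]methyl}-1-methylcyclohex-3-en-1-yl]ethan-1-one | O[C@H]1CC=C(COCc2ccc(OC)cc2)[C@H](CO[Si](c2ccccc2)(c2ccccc2)C(C)(C)C)[C@@]1(C)C(C)=O | intermediate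
18 | prop-2-yn-1-ol | OCC#C | starting material
19 | alkenylmagnesium alkoxide (4-methyl-2,5-dihydro-1,2-oxamagnesole) | CC1=C[Mg]OC1 | intermediate (not isolated)
20 | (2Z)-3-iodo-2-methylprop-2-en-1-ol | OC/C(C)=C\I | intermediate
21 | (1Z)-3-bromo-1-iodo-2-methylprop-1-ene | BrC/C(C)=C\I | intermediate
22 | dilithium alkoxide enolate of 17 | [Li]O[C@H]1CC=C(COCc2ccc(OC)cc2)[C@H](CO[Si](c2ccccc2)(c2ccccc2)C(C)(C)C)[C@@]1(C)C(=C)O[Li] | intermediate (not isolated)
23 | (4Z)-1-[(1R,2S,6S)-2-{[(tert-butyldiphenylsilyl)oxy]methyl}-6-hydroxy-3-{[(4-methoxybenzyl)oxy]methyl}-1-methylcyclohex-3-en-1-yl]-5-iodo-4-methylpent-4-en-1-one | O[C@H]1CC=C(COCc2ccc(OC)cc2)[C@H](CO[Si](c2ccccc2)(c2ccccc2)C(C)(C)C)[C@@]1(C)C(=O)CC/C(C)=C\I | intermediate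
24 | (1S,4Z)-1-[(1S,2S,6S)-2-{[(tert-butyldiphenylsilyl)oxy]methyl}-6-hydroxy-3-{[(4-methoxybenzyl)oxy]methyl}-1-methylcyclohex-3-en-1-yl]-5-iodo-4-methylpent-4-en-1-ol (2,14-anti diol; 1S,2S,10S,14S in briarane numbering) | O[C@H]1CC=C(COCc2ccc(OC)cc2)[C@H](CO[Si](c2ccccc2)(c2ccccc2)C(C)(C)C)[C@@]1(C)[C@@H](O)CC/C(C)=C\I | intermediate
25 | 2,14-diacetate of 24: cyclohexene (C1, C10–C14, Δ11) with β-CH3 and α-[(1S,4Z)-1-acetoxy-5-iodo-4-methylpent-4-enyl] on C1, β-CH2OTBDPS on C10, CH2OPMB on C11, α-OAc on C14 | CC(=O)O[C@H]1CC=C(COCc2ccc(OC)cc2)[C@H](CO[Si](c2ccccc2)(c2ccccc2)C(C)(C)C)[C@@]1(C)[C@@H](OC(C)=O)CC/C(C)=C\I | intermediate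
26 | C9 alcohol: 25 with CH2OH on C10 | CC(=O)O[C@H]1CC=C(COCc2ccc(OC)cc2)[C@H](CO)[C@@]1(C)[C@@H](OC(C)=O)CC/C(C)=C\I | intermediate
27 | C9 aldehyde: 25 with CHO on C10 | CC(=O)O[C@H]1CC=C(COCc2ccc(OC)cc2)[C@H](C=O)[C@@]1(C)[C@@H](OC(C)=O)CC/C(C)=C\I | intermediate
28 | β-ketophosphonate: 25 with C(=O)CH2P(O)(OMe)2 on C10 (C9 ketone, C8 methylene) | CC(=O)O[C@H]1CC=C(COCc2ccc(OC)cc2)[C@H](C(=O)CP(=O)(OC)OC)[C@@]1(C)[C@@H](OC(C)=O)CC/C(C)=C\I | intermediate
29 | (2R)-2-bromopropanoic acid | C[C@@H](Br)C(=O)O | starting material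
30 | tert-butyl (2R)-2-bromopropanoate | C[C@@H](Br)C(=O)OC(C)(C)C | intermediate
31 | sodium enolate of 28 | CC(=O)O[C@H]1CC=C(COCc2ccc(OC)cc2)[C@H](C(O[Na])=CP(=O)(OC)OC)[C@@]1(C)[C@@H](OC(C)=O)CC/C(C)=C\I | intermediate (not isolated)
32 | alkylated β-ketophosphonate: 28 carrying CH(CH3)CO2t-Bu on C8 (C17 as in the target, C8 epimers) | CC(=O)O[C@H]1CC=C(COCc2ccc(OC)cc2)[C@H](C(=O)C([C@@H](C)C(=O)OC(C)(C)C)P(=O)(OC)OC)[C@@]1(C)[C@@H](OC(C)=O)CC/C(C)=C\I | intermediate
33 | (Z)-enal phosphonate: 32 with CHO (C7) in place of iodine on C6 | CC(=O)O[C@H]1CC=C(COCc2ccc(OC)cc2)[C@H](C(=O)C([C@@H](C)C(=O)OC(C)(C)C)P(=O)(OC)OC)[C@@]1(C)[C@@H](OC(C)=O)CC/C(C)=C\C=O | intermediate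
34 | tert-butyl (1S,2S,5Z,7E,10S,14S,17R)-2,14-diacetoxy-20-[(4-methoxybenzyl)oxy]-9-oxobriara-5,7,11-trien-18-oate | CC(=O)O[C@H]1CC=C(COCc3ccc(OC)cc3)[C@H]2[C@@]1(C)[C@@H](OC(C)=O)CC/C(C)=C\C=C(/[C@@H](C)C(=O)OC(C)(C)C)C2=O | intermediate
35 | tert-butyl (1S,2S,5Z,7R,8S,10S,14S,17R)-2,14-diacetoxy-7,8-epoxy-20-[(4-methoxybenzyl)oxy]-9-oxobriara-5,11-dien-18-oate | CC(=O)O[C@H]1CC=C(COCc3ccc(OC)cc3)[C@H]2[C@@]1(C)[C@@H](OC(C)=O)CC/C(C)=C\[C@H]3O[C@]3([C@@H](C)C(=O)OC(C)(C)C)C2=O | intermediate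
36 | (1S,2S,5Z,7S,8S,10S,14S,17R)-2,14-diacetoxy-8,20-dihydroxy-9-oxobriara-5,11-dien-18,7-olide (CNP0140109.1) | CC(=O)O[C@H]1CC=C(CO)[C@@H]2C(=O)[C@@]3(O)[C@H](/C=C(/C)CC[C@H](OC(C)=O)[C@]21C)OC(=O)[C@@H]3C | target

**Step count and risks**

Total step count: 24. Longest linear sequence: 20 steps (1–3, 5–10, 13–18, 20–24).

Steps most likely to fail:

Step 9 (boat Ireland–Claisen). The ketene acetal is fully substituted and the Z-olefin points its CH2OTBDPS group into the bicyclic transition state, so the rearrangement may be too slow.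

Step 22 (HWE closure of the ten-membered ring). A medium ring, an α-branched phosphonate and a conjugated aldehyde may favour oligomers or the 7Z isomer. Fallback: set out from 32 and leave out step 21. Intermolecular HWE with formaldehyde (aq. CH2O, K2CO3, THF, 0 °C) gives the α-methylene ketone F1. Ring closure is then moved to the C6–C7 bond by an intramolecular Mizoroki–Heck reaction of the vinyl iodide onto the terminal CH2 (Pd(OAc)2, Bu4NCl, K2CO3, DMF, high dilution). β-Hydride elimination toward C7 restores the conjugated C7=C8 bond and comes back to the route at 34.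

Step 23 (face and site of the nucleophilic epoxidation). The wrong olefin face would give the 7,8-bis-epimer, and base may also epimerise C10. Fallback: set out from 34. Luche reduction (NaBH4, CeCl3·7H2O, MeOH, −40 °C) gives the C9 allylic alcohol F2. Hydroxyl-directed epoxidation (VO(acac)2, t-BuOOH, CH2Cl2, 0 °C) then attacks only the adjacent C7=C8 bond under non-basic conditions and gives the epoxy alcohol F3. Dess–Martin oxidation of F3 comes back to the route at 35.

Further compounds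
F1 | step 22 | α-methylene ketone (32 with C8=CH2 in place of H and P(O)(OMe)2 on C8) | CC(=O)O[C@H]1CC=C(COCc2ccc(OC)cc2)[C@H](C(=O)C(=C)[C@@H](C)C(=O)OC(C)(C)C)[C@@]1(C)[C@@H](OC(C)=O)CC/C(C)=C\I
F2 | step 23 | C9 allylic alcohol (34 with CH–OH at C9; C9 epimers) | CC(=O)O[C@H]1CC=C(COCc3ccc(OC)cc3)[C@H]2[C@@]1(C)[C@@H](OC(C)=O)CC/C(C)=C\C=C(/[C@@H](C)C(=O)OC(C)(C)C)C2O
F3 | step 23 | 7,8-epoxy C9 alcohol (35 with CH–OH at C9; C9 epimers) | CC(=O)O[C@H]1CC=C(COCc3ccc(OC)cc3)[C@H]2[C@@]1(C)[C@@H](OC(C)=O)CC/C(C)=C\[C@H]3O[C@]3([C@@H](C)C(=O)OC(C)(C)C)C2O
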